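Retrosynthesis cuts, in order: the C15–O acyl bond of the ester; the C15–O bond together with the C14=C15 unsaturation (hydration of a vinyl group); the C13–C14 bond (a vinyl unit joined to a C13 secondary boronic ester); the C13–B bond (back to a terminal C13=C16 alkene); and the side chain back to the C18 methyl ketone obtained from sclareol.
Forward: rings A and B (the trans-decalin with C5, C8, C9, C10 and the C8 tertiary alcohol) are taken intact from sclareol and never touched. The chain is trimmed to C13 (ketone, then C13=C16 alkene), borylated at C13, joined to the C14–C15 vinyl unit, oxidised at C15 and acylated.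
Stereochemistry: C5, C8, C9 and C10 come from sclareol. C13, the only stereocentre outside the rings, is set by a chiral copper catalyst in a Markovnikov protoboration and carried with retention through the boron-to-carbon shift that makes C13–C14.
Enabling feature: C13 is a methyl-bearing CH between C12H2 and C14H2, insulated from C9 of ring B by the C11–C12 ethylene, so no substrate control reaches it. As a C13–B(pin) centre it is configurationally stable and its C–B bond migrates to a vinyl carbon with retention, while the hindered C8 hydroxyl can stay free throughout.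

Key step: step 5

Remark: labdane numbering is used (side chain C11–C16, C16 being the methyl group on C13); in step 4 the ligand antipode is taken as the one that delivers the (S)-2-borylalkane from a 1-alkene, the ring stereocentres being too remote to bias the choice.

Step 1
Reactants: 1 sclareol
Product: 3 8α-hydroxy-14,15-dinorlabdan-13-one, via (13R)-labdane-8α,13,14,15-tetraol 2 (not isolated)
Conditions: OsO4 (2 mol%), NaIO4 (4 equiv), 2,6-lutidine (2 equiv), dioxane/H2O 3:1, rt
Reagents that add atoms: none
Why: Lemieux–Johnson oxidation, in which osmium-catalysed dihydroxylation of the only alkene (C14=C15) gives tetraol 2 and periodate then cleaves its tertiary–secondary 13,14-glycol, so that the C13 carbinol oxygen of sclareol becomes the ketone oxygen of 3 while C5, C8, C9, C10 and the C8 tertiary alcohol are untouched and lutidine keeps the medium from becoming acidic enough to cyclodehydrate the δ-hydroxy ketone.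

Step 2
Reactants: 3 8α-hydroxy-14,15-dinorlabdan-13-one
Product: 4 (E)-tosylhydrazone of 3
Conditions: TsNHNH2 (1.1 equiv), MeOH, rt to 40 °C
Reagents that add atoms: 4-methylbenzenesulfonohydrazide, Cc1ccc(cc1)S(=O)(=O)NN
Why: Hydrazone formation by condensation of the unhindered methyl ketone with tosylhydrazide should need no acid and give mainly the E isomer, with the sulfonamide nitrogen syn to the C16 methyl group as wanted for the next step, and no stereocentre is affected.

Step 3
Reactants: 4 (E)-tosylhydrazone of 3
Product: 6 14,15-dinorlabd-13(16)-en-8α-ol, via C13 vinyllithium 5 (not isolated)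
Conditions: n-BuLi (3.5 equiv), TMEDA, THF, −78 °C to rt; then H2O
Reagents that add atoms: none
Why: Shapiro reaction, in which after removal of the O–H and N–H protons the third equivalent of base deprotonates the C16 methyl group (the kinetically most accessible α-hydrogen, syn to the sulfonamide nitrogen), the dianion loses sulfinate and N2 to give vinyllithium 5 with the double bond fixed at C13=C16, and water protonates C13 to the terminal alkene.

Step 4
Reactants: 6 14,15-dinorlabd-13(16)-en-8α-ol
Product: 7 (13S)-13-(pinacolatoboryl)-14,15-dinorlabdan-8α-ol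
Conditions: (ANIPE)CuCl (5 mol%, a bulky C2-symmetric chiral N-heterocyclic carbene complex, antipode for 13S), NaOt-Bu (10 mol%), B2pin2 (1.5 equiv), MeOH (2 equiv), THF, rt
Reagents that add atoms: bis(pinacolato)diboron, CC1(C)OB(OC1(C)C)B1OC(C)(C)C(C)(C)O1
Why: Ligand-controlled copper-catalysed Markovnikov protoboration of an unactivated 1-alkene, in which the Cu–Bpin species adds across C13=C16 with boron on the internal carbon because the bulky chiral carbene disfavours terminal borylation, the same ligand discriminates the two alkene faces and so sets C13 (13S) by catalyst control alone (C9 is three bonds away), and methanol cleaves the C16–Cu bond to leave the methyl group.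

Step 5
Reactants: 7 (13S)-13-(pinacolatoboryl)-14,15-dinorlabdan-8α-ol; 8 vinylmagnesium bromide
Product: 11 (13S)-labd-14-en-8α-ol, via vinylboronate complex 9 (not isolated), via β-iodoalkylboronic ester 10 (not isolated)
Conditions: CH2=CHMgBr (4 equiv), THF/DMSO 1:1, rt; then I2 (4 equiv) in THF, 0 °C; then NaOMe (8 equiv) in MeOH, 0 °C to rt
Reagents that add atoms: none
Why: Zweifel olefination, in which the vinyl Grignard reagent adds to boron of 7 to give the tetracoordinate boronate complex 9, iodine activates the vinyl group as an iodonium ion and triggers a 1,2-shift of the C13 secondary alkyl group from boron to the adjacent vinyl carbon (the event that forms C13–C14) to give the β-iodoalkylboronic ester 10, and methoxide then effects anti-elimination of boron and iodine to unveil the C14=C15 alkene. The closest known reaction type is the iodine-induced vinylation of enantioenriched secondary alkyl pinacol boronic esters, a boron-to-carbon 1,2-metallate rearrangement followed by elimination. No ring is closed. No new stereocentre remains in the product, since C13 migrates with retention (the C–B σ bond shifts as an electron pair and the carbon never becomes planar) so the catalyst-set 13S configuration passes unchanged into 11, and the C14 stereocentre of 10 is transient and erased on elimination. The step needs stereospecific migration of the alkyl group in preference to a pinacol oxygen and clean boronate formation at a hindered secondary boron, which should be secured by the closed-shell iodonium pathway at low temperature, by the higher migratory aptitude of carbon over the chelating alkoxy ligands, and by the C8 alkoxide (formed from one sacrificial equivalent of Grignard reagent) being too hindered to bind boron.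

Step 6
Reactants: 11 (13S)-labd-14-en-8α-ol
Product: 13 (13S)-labdane-8α,15-diol, via B-alkyl-9-BBN adduct 12 (not isolated)
Conditions: 9-BBN (3 equiv), THF, 0 °C to rt; then 3 M NaOH, 30% H2O2, 0 °C to rt
Reagents that add atoms: hydrogen peroxide, OO
Why: Hydroboration–oxidation, in which 9-BBN adds to the monosubstituted C14=C15 alkene with boron on the terminal C15 for steric reasons and alkaline H2O2 replaces boron by hydroxyl, the allylic C13 stereocentre being a spectator.

Step 7
Reactants: 13 (13S)-labdane-8α,15-diol; 14 3-phenylpropanoyl chloride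
Product: 15 (13S)-8α-hydroxylabdan-15-yl 3-phenylpropanoate
Conditions: 14 (1.1 equiv), pyridine (2 equiv), CH2Cl2, 0 °C to rt
Reagents that add atoms: none
Why: Acylation of an alcohol with an acid chloride in the presence of pyridine, in which the primary C15 hydroxyl should react far faster than the C8 tertiary hydroxyl flanked by the C10 quaternary centre, so that monoesterification is selective without protection.

Compound list
1 | sclareol, (13R)-labd-14-ene-8α,13-diol, (1R,2R,4aS,8aS)-1-[(3R)-3-hydroxy-3-methylpent-4-en-1-yl]-2,5,5,8a-tetramethyldecahydronaphthalen-2-ol | C=C[C@](C)(O)CC[C@@H]1[C@@]2(C)CCCC(C)(C)[C@@H]2CC[C@@]1(C)O | starting material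
2 | (13R)-labdane-8α,13,14,15-tetraol, both C14 epimers | OCC(O)[C@](C)(O)CC[C@@H]1[C@@]2(C)CCCC(C)(C)[C@@H]2CC[C@@]1(C)O | intermediate
3 | 8α-hydroxy-14,15-dinorlabdan-13-one, 4-[(1R,2R,4aS,8aS)-2-hydroxy-2,5,5,8a-tetramethyldecahydronaphthalen-1-yl]butan-2-one | CC(=O)CC[C@@H]1[C@@]2(C)CCCC(C)(C)[C@@H]2CC[C@@]1(C)O | intermediate
4 | (E)-tosylhydrazone of 3, N'-[(2E)-4-[(1R,2R,4aS,8aS)-2-hydroxy-2,5,5,8a-tetramethyldecahydronaphthalen-1-yl]butan-2-ylidene]-4-methylbenzenesulfonohydrazide | C/C(CC[C@@H]1[C@@]2(C)CCCC(C)(C)[C@@H]2CC[C@@]1(C)O)=N\NS(=O)(=O)c1ccc(C)cc1 | intermediate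
5 | C13 vinyllithium, 13-lithio-14,15-dinorlabd-13(16)-en-8α-ol as its C8 lithium alkoxide | [Li]C(=C)CC[C@@H]1[C@@]2(C)CCCC(C)(C)[C@@H]2CC[C@@]1(C)O[Li] | intermediate
6 | 14,15-dinorlabd-13(16)-en-8α-ol, (1R,2R,4aS,8aS)-1-(but-3-en-1-yl)-2,5,5,8a-tetramethyldecahydronaphthalen-2-ol | C=CCC[C@@H]1[C@@]2(C)CCCC(C)(C)[C@@H]2CC[C@@]1(C)O | intermediate
7 | (13S)-13-(pinacolatoboryl)-14,15-dinorlabdan-8α-ol, (1R,2R,4aS,8aS)-2,5,5,8a-tetramethyl-1-[(3S)-3-(4,4,5,5-tetramethyl-1,3,2-dioxaborolan-2-yl)butyl]decahydronaphthalen-2-ol | C[C@H](B1OC(C)(C)C(C)(C)O1)CC[C@@H]1[C@@]2(C)CCCC(C)(C)[C@@H]2CC[C@@]1(C)O | intermediate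
8 | vinylmagnesium bromide | C=C[Mg]Br | starting material
9 | vinylboronate complex, B-vinyl ate complex of 7 as bromomagnesium salt, C8 as bromomagnesium alkoxide, C13 as in 7 | C[C@H]([B-]1(C=C)OC(C)(C)C(C)(C)O1)CC[C@@H]1[C@@]2(C)CCCC(C)(C)[C@@H]2CC[C@@]1(C)O[Mg]Br.[Mg+]Br | intermediate
10 | β-iodoalkylboronic ester, (13S)-15-iodo-14-(pinacolatoboryl)labdan-8α-ol as its bromomagnesium alkoxide, both C14 epimers | C[C@H](C(CI)B1OC(C)(C)C(C)(C)O1)CC[C@@H]1[C@@]2(C)CCCC(C)(C)[C@@H]2CC[C@@]1(C)O[Mg]Br | intermediate
11 | (13S)-labd-14-en-8α-ol, (1R,2R,4aS,8aS)-2,5,5,8a-tetramethyl-1-[(3S)-3-methylpent-4-en-1-yl]decahydronaphthalen-2-ol | C[C@H](C=C)CC[C@@H]1[C@@]2(C)CCCC(C)(C)[C@@H]2CC[C@@]1(C)O | intermediate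
12 | B-alkyl-9-BBN adduct, 9-(8α-hydroxylabdan-15-yl)-9-borabicyclo[3.3.1]nonane, C13 as in 11 | C[C@H](CCB1C2CCCC1CCC2)CC[C@@H]1[C@@]2(C)CCCC(C)(C)[C@@H]2CC[C@@]1(C)O | intermediate
13 | (13S)-labdane-8α,15-diol, (1R,2R,4aS,8aS)-1-[(3S)-5-hydroxy-3-methylpentyl]-2,5,5,8a-tetramethyldecahydronaphthalen-2-ol | C[C@H](CCO)CC[C@@H]1[C@@]2(C)CCCC(C)(C)[C@@H]2CC[C@@]1(C)O | intermediate
14 | 3-phenylpropanoyl chloride | O=C(Cl)CCc1ccccc1 | starting material
15 | (13S)-8α-hydroxylabdan-15-yl 3-phenylpropanoate, (3S)-5-[(1R,2R,4aS,8aS)-2-hydroxy-2,5,5,8a-tetramethyldecahydronaphthalen-1-yl]-3-methylpentyl 3-phenylpropanoate | C[C@H](CCOC(=O)CCc1ccccc1)CC[C@@H]1[C@@]2(C)CCCC(C)(C)[C@@H]2CC[C@@]1(C)O | target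

Total step count: 7. Longest linear sequence: 7 steps (1 to 15); 8 and 14 are commercial.

Steps most likely to fail

Step 4. The borylcupration of an unbiased 1-alkene may lose regiocontrol (boron delivered to the terminal C16) or show poor facial selectivity, since only the ligand differentiates the two ends and faces of the alkene. The fallback sets out from hydrazone 4 and returns to the route at 7. The conditions of step 3 would be kept, but vinyllithium 5 would be trapped at −78 °C with 2-isopropoxy-4,4,5,5-tetramethyl-1,3,2-dioxaborolane instead of water, which should give 13-(pinacolatoboryl)-14,15-dinorlabd-13(16)-en-8α-ol F1. Asymmetric hydrogenation of this 1,1-disubstituted alkenyl boronate ([Rh(cod)2]BF4, a chiral ferrocenyl bisphosphine, H2, 1,2-dichloroethane, rt) should then give 7. Boron is already fixed on C13, so regiochemistry is no longer in question and only the face of hydrogen delivery has to be controlled.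

Step 5. Formation of the boronate complex at the hindered secondary boron may be incomplete, or the Grignard reagent may add more than once with displacement of pinacol, so that material is diverted before the iodine-triggered shift. The fallback sets out from ketone 3 and returns to the route at diol 13. Horner–Wadsworth–Emmons olefination of 3 (triethyl phosphonoacetate, NaH, THF, 0 °C to rt) should form the C13=C14 bond and give ethyl (13E)-8α-hydroxylabd-13-en-15-oate F2. Reduction with i-Bu2AlH (CH2Cl2, −78 °C) should give (13E)-labd-13-ene-8α,15-diol F3. Hydroxyl-directed asymmetric hydrogenation of this (E)-3-methylalk-2-en-1-ol (H2, Ru(OAc)2[(R)-BINAP], MeOH) should then set C13 and give 13; the sense is assigned by analogy with the hydrogenation of geraniol to (S)-citronellol by the same catalyst antipode.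

Step 3. Deprotonation may leak to the C12 side of the hydrazone, or dianion formation may stall in the presence of the lithium alkoxide, which would erode the position of the double bond. The fallback sets out from ketone 3 and returns to the route at alkene 6. Kinetic deprotonation of the methyl group with LiN(i-Pr)2 (2.2 equiv, THF, −78 °C) and trapping with PhNTf2 should give 8α-hydroxy-14,15-dinorlabd-13(16)-en-13-yl trifluoromethanesulfonate F4. Palladium-catalysed formate reduction (Pd(OAc)2, PPh3, Bu3N, HCO2H, DMF, 60 °C) should then give 6.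

Further compounds
F1 | step 4 | 13-(pinacolatoboryl)-14,15-dinorlabd-13(16)-en-8α-ol | C=C(B1OC(C)(C)C(C)(C)O1)CC[C@@H]1[C@@]2(C)CCCC(C)(C)[C@@H]2CC[C@@]1(C)O
F2 | step 5 | ethyl (13E)-8α-hydroxylabd-13-en-15-oate | CCOC(=O)/C=C(\C)CC[C@@H]1[C@@]2(C)CCCC(C)(C)[C@@H]2CC[C@@]1(C)O
F3 | step 5 | (13E)-labd-13-ene-8α,15-diol | OC/C=C(\C)CC[C@@H]1[C@@]2(C)CCCC(C)(C)[C@@H]2CC[C@@]1(C)O
F4 | step 3 | 8α-hydroxy-14,15-dinorlabd-13(16)-en-13-yl trifluoromethanesulfonate | C=C(OS(=O)(=O)C(F)(F)F)CC[C@@H]1[C@@]2(C)CCCC(C)(C)[C@@H]2CC[C@@]1(C)O
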